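**Plan**
1. Retrosynthesis: the C7=C8 alkene is put back into the azepane (ring B), and ring B is then cut in one operation at N4–C5 and C9–C9a. This leaves a 1-pyrroline (ring A, N4=C9a) that already carries the C3 lactone, and an open C5–C17 chain that carries the C11 lactone, a leaving group on C5 and an allylsilane (Si on C7, C8=C9).
2. Enabling feature: N4=C9a is nucleophilic at N4 and, once N-alkylated, electrophilic at C9a, while C5 and C9 are 1,5-related. N-alkylation followed by allylsilane attack is therefore a formal [5+2] annulation that closes ring B.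
3. The allylsilane comes from an Eschenmoser–Claisen rearrangement of a (Z)-γ-silyl allylic alcohol ([3,3] relay C9–O → C7–Si). The pyrroline comes from L-glutamic acid by a chelate-controlled Barbier lactone synthesis and a lactam.
4. Forward order: C11 lactone, then the chain; C3 lactone, then ring A; ring B in the key step; hydrogenation last.
5. Stereochemistry: C3 from L-glutamic acid, C18 by chelation, C20 by cis-hydrogenation, C10/C11 by catalyst-controlled anti-allylboration, C13 by trans-alkylation. In the key step C9a follows from C3 (2,5-trans) and C9 from the temporary C7–Si centre (anti-SE2′).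

Key step: step 15

Remark: the target is read from the SMILES as the (3S,9R,9aS,10S,11R,13S,18S,20S) isomer. Atoms are numbered as in pyrrolo[1,2-a]azepine (C1–C3, N4, C5–C9, C9a); C10 is the CH(Et) carbon, C11–C14 the lactone on C10 (CH3 on C13), C18–C21 the lactone on C3 (CH3 on C20).

**Step 1**
Reactants: 1 (2E)-pent-2-en-1-ol
Product: 2 4,4,5,5-tetramethyl-2-[(2E)-pent-2-en-1-yl]-1,3,2-dioxaborolane
Conditions: B2pin2, Pd(MeCN)4(BF4)2 (cat.), DMSO/MeOH, 50 °C
Reagents that add atoms: bis(pinacolato)diboron, CC1(C)OB(OC1(C)C)B1OC(C)(C)C(C)(C)O1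
Why: Palladium-catalysed borylation of the allylic alcohol through a π-allyl complex should give the linear (E)-allylboronate, and no stereocentre is formed.

**Step 2**
Reactants: 2 4,4,5,5-tetramethyl-2-[(2E)-pent-2-en-1-yl]-1,3,2-dioxaborolane; 3 methyl 4-oxobutanoate
Product: 5 (5R)-5-[(3S)-pent-1-en-3-yl]oxolan-2-one, via hydroxy ester 4 (not isolated)
Conditions: (S)-TRIP phosphoric acid (5 mol %), 4 Å MS, toluene, −30 °C; then p-TsOH·H2O (cat.), CH2Cl2, rt
Reagents that add atoms: none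
Why: Brønsted-acid-catalysed allylboration through a closed chair (Zimmerman–Traxler) transition state, in which the (E)-γ-ethyl group gives the anti C10/C11 pair and the (S)-acid is the antipode expected to direct the allyl group to the Si face of the aldehyde (10S,11R), after which the γ-hydroxy ester lactonizes.

**Step 3**
Reactants: 5 (5R)-5-[(3S)-pent-1-en-3-yl]oxolan-2-one
Product: 6 (3S,5R)-3-methyl-5-[(3S)-pent-1-en-3-yl]oxolan-2-one
Conditions: LiN(i-Pr)2, THF, −78 °C; MeI, −78 °C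
Reagents that add atoms: iodomethane, CI
Why: Alkylation of the lactone lithium enolate takes place anti to the branched C5 substituent and should give the 3,5-trans lactone (13S).

**Step 4**
Reactants: 6 (3S,5R)-3-methyl-5-[(3S)-pent-1-en-3-yl]oxolan-2-one
Product: 7 (2R)-2-[(2R,4S)-4-methyl-5-oxooxolan-2-yl]butanal
Conditions: O3, CH2Cl2, −78 °C; PPh3, −78 °C → rt; used crude
Reagents that add atoms: ozone, [O-][O+]=O
Why: Ozonolysis with reductive work-up cleaves the only C=C bond under neutral conditions, so the α-centre C10 and the β-acyloxy group should survive.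

**Step 5**
Reactants: 7 (2R)-2-[(2R,4S)-4-methyl-5-oxooxolan-2-yl]butanal
Product: 8 (3S,4S)-4-[(2R,4S)-4-methyl-5-oxooxolan-2-yl]-1-(trimethylsilyl)hex-1-yn-3-ol
Conditions: (iodoethynyl)trimethylsilane, CrCl2, THF, rt
Reagents that add atoms: (iodoethynyl)trimethylsilane, C[Si](C)(C)C#CI
Why: Nozaki–Hiyama-type addition of an alkynylchromium reagent is non-basic and selective for the aldehyde over the lactone, and Felkin–Anh attack anti to C11, reinforced by the anti α-ethyl/β-acyloxy pattern, should give the (9S)-carbinol.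

**Step 6**
Reactants: 8 (3S,4S)-4-[(2R,4S)-4-methyl-5-oxooxolan-2-yl]-1-(trimethylsilyl)hex-1-yn-3-ol
Product: 9 (1Z,3S,4S)-4-[(2R,4S)-4-methyl-5-oxooxolan-2-yl]-1-(trimethylsilyl)hex-1-en-3-ol
Conditions: H2 (1 atm), Pd/CaCO3 poisoned with Pb(OAc)2, quinoline, EtOAc, rt
Reagents that add atoms: none
Why: syn-Semihydrogenation of the silylalkyne on poisoned palladium should stop at the (Z)-vinylsilane without touching the stereocentres.

**Step 7**
Reactants: 9 (1Z,3S,4S)-4-[(2R,4S)-4-methyl-5-oxooxolan-2-yl]-1-(trimethylsilyl)hex-1-en-3-ol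
Product: 10 (3R,4E,6S)-N,N-dimethyl-6-[(2R,4S)-4-methyl-5-oxooxolan-2-yl]-3-(trimethylsilyl)oct-4-enamide
Conditions: MeC(OMe)2NMe2, xylene, 140 °C
Reagents that add atoms: 1,1-dimethoxy-N,N-dimethylethan-1-amine, COC(C)(OC)N(C)C
Why: Eschenmoser–Claisen rearrangement, in which the ketene N,O-acetal on the C9 oxygen undergoes a suprafacial [3,3] shift that passes the C9–O chirality to the new C6–C7 bond, so that with the C10 side chain equatorial the (9S,Z) substrate should give the (E)-C8=C9 alkene and the (7R)-allylsilane.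

**Step 8**
Reactants: 10 (3R,4E,6S)-N,N-dimethyl-6-[(2R,4S)-4-methyl-5-oxooxolan-2-yl]-3-(trimethylsilyl)oct-4-enamide
Product: 12 (3R,4E,6S)-6-[(2R,4S)-4-methyl-5-oxooxolan-2-yl]-3-(trimethylsilyl)oct-4-en-1-ol, via β-silyl aldehyde 11 (not isolated)
Conditions: Cp2Zr(H)Cl, THF, rt; then NaBH4, MeOH, 0 °C
Reagents that add atoms: none
Why: Cp2Zr(H)Cl reduces the tertiary amide to the aldehyde through a stable zirconated hemiaminal and prefers amides to esters, and NaBH4 at 0 °C then reduces the aldehyde but not the lactone.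

**Step 9**
Reactants: 13 (2S)-5-tert-butoxy-2-[(tert-butoxycarbonyl)amino]-5-oxopentanoic acid (Boc-L-Glu(Ot-Bu)-OH)
Product: 14 tert-butyl (4S)-4-[(tert-butoxycarbonyl)amino]-5-[methoxy(methyl)amino]-5-oxopentanoate
Conditions: MeNHOMe·HCl, EDC·HCl, HOBt, N-methylmorpholine, CH2Cl2, 0 °C → rt
Reagents that add atoms: N,O-dimethylhydroxylamine hydrochloride, CNOC.Cl
Why: Carbodiimide amide coupling of a urethane-protected amino acid should proceed without racemization at C3.

**Step 10**
Reactants: 14 tert-butyl (4S)-4-[(tert-butoxycarbonyl)amino]-5-[methoxy(methyl)amino]-5-oxopentanoate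
Product: 15 tert-butyl (4S)-4-[(tert-butoxycarbonyl)amino]-5-oxopentanoate
Conditions: LiAlH4, THF, −40 °C; aq KHSO4; used crude
Reagents that add atoms: none
Why: Reduction of the N-methoxy-N-methylamide stops at the chelated tetrahedral intermediate and gives the aldehyde on work-up, while the tert-butyl ester and the carbamate should survive at low temperature.

**Step 11**
Reactants: 15 tert-butyl (4S)-4-[(tert-butoxycarbonyl)amino]-5-oxopentanoate
Product: 17 tert-butyl (4S)-4-[(tert-butoxycarbonyl)amino]-4-[(2S)-4-methylidene-5-oxooxolan-2-yl]butanoate, via hydroxy diester 16 (not isolated)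
Conditions: ethyl 2-(bromomethyl)prop-2-enoate, Zn, THF/sat. aq NH4Cl, 0 °C → rt; then pyridinium p-toluenesulfonate (cat.), toluene, 60 °C
Reagents that add atoms: ethyl 2-(bromomethyl)prop-2-enoate, C=C(CBr)C(=O)OCC
Why: Barbier addition of the 2-(ethoxycarbonyl)allylzinc reagent under Cram-chelate control (zinc bridging the carbamate and the aldehyde oxygen, attack past the C3 hydrogen) should give the syn amino alcohol (3S,18S), which closes to the α-methylene lactone.

**Step 12**
Reactants: 17 tert-butyl (4S)-4-[(tert-butoxycarbonyl)amino]-4-[(2S)-4-methylidene-5-oxooxolan-2-yl]butanoate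
Product: 18 tert-butyl (4S)-4-[(tert-butoxycarbonyl)amino]-4-[(2S,4S)-4-methyl-5-oxooxolan-2-yl]butanoate
Conditions: H2 (1 atm), 10% Pd/C, EtOAc, rt
Reagents that add atoms: none
Why: Heterogeneous hydrogenation delivers hydrogen to the exocyclic alkene from the lactone face opposite the C18 substituent and so places the new methyl group cis to it (20S).

**Step 13**
Reactants: 18 tert-butyl (4S)-4-[(tert-butoxycarbonyl)amino]-4-[(2S,4S)-4-methyl-5-oxooxolan-2-yl]butanoate
Product: 20 (5S)-5-[(2S,4S)-4-methyl-5-oxooxolan-2-yl]pyrrolidin-2-one, via amino acid trifluoroacetate 19 (not isolated)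
Conditions: CF3CO2H/CH2Cl2 (1:1), 0 °C → rt, concentrate; then EDC·HCl, HOBt, i-Pr2NEt, CH2Cl2 (0.01 M), 0 °C → rt
Reagents that add atoms: none
Why: Acidolysis removes the Boc group and the tert-butyl ester, and carbodiimide activation of the γ-amino acid at high dilution should close the five-membered lactam faster than the amine can attack the lactone carbonyl.

**Step 14**
Reactants: 20 (5S)-5-[(2S,4S)-4-methyl-5-oxooxolan-2-yl]pyrrolidin-2-one
Product: 21 (2S)-2-[(2S,4S)-4-methyl-5-oxooxolan-2-yl]-3,4-dihydro-2H-pyrrole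
Conditions: Cp2Zr(H)Cl (2.2 equiv), THF, −20 °C → rt; filtered through basic alumina and used at once
Reagents that add atoms: none
Why: Cp2Zr(H)Cl converts secondary lactams into cyclic imines (N–H zirconation, hydrozirconation of C=O, loss of the zirconium oxide) and reacts with amides faster than with esters, so the lactone and C3 should be untouched.

**Step 15**
Reactants: 12 (3R,4E,6S)-6-[(2R,4S)-4-methyl-5-oxooxolan-2-yl]-3-(trimethylsilyl)oct-4-en-1-ol; 21 (2S)-2-[(2S,4S)-4-methyl-5-oxooxolan-2-yl]-3,4-dihydro-2H-pyrrole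
Product: 24 (3S,5R)-3-methyl-5-[(1S)-1-[(3S,9R,9aS)-3-[(2S,4S)-4-methyl-5-oxooxolan-2-yl]-2,3,5,6,9,9a-hexahydro-1H-pyrrolo[1,2-a]azepin-9-yl]propyl]oxolan-2-one, via primary triflate 22 (not isolated), via pyrrolinium triflate 23 (not isolated)
Conditions: 12, Tf2O, 2,6-di-tert-butyl-4-methylpyridine, CH2Cl2, −78 °C; then 21 (1.2 equiv), −78 °C → rt; aq NaHCO3
Reagents that add atoms: none
Why: Triflate 22 alkylates the sp2 nitrogen of imine 21 to the N-alkyl-1-pyrrolinium ion 23, whose C9a is then attacked intramolecularly by C9, the γ-carbon of the allylsilane, with loss of the silyl group to triflate and shift of the double bond to C7=C8 (anti-SE2′). The closest known reaction type is the allylsilane-terminated iminium-ion cyclization (silyl aza-Prins, aza-Hosomi–Sakurai) that gives 2,3,4,7-tetrahydroazepines, here fed by N-alkylation of a cyclic imine instead of an amine/aldehyde condensation. Ring B closes in a 7-endo-trig mode on both the C=N+ and the C=C bond, and the β-silicon effect of the C7–Si bond secures bonding at C9 (seven-membered ring, cation at C8) against bonding at C8 (six-membered ring). C9a is controlled by C3: allylic 1,3-strain with the N–CH2 group turns the lactone substituent pseudo-axial, so C9 adds to the opposite face and gives the 2,5-trans pyrrolidine (9aS). C9 is controlled by the temporary C7 centre: with C6 held syn to C9 as the cis ring alkene requires, C9a enters the (E)-alkene anti to the C–Si bond, which turns (7R) into (9R) with the C10 side chain pseudo-equatorial and anti to N+. The step needs N-alkylation to outrun elimination of the triflate and self-condensation of the imine, which the non-basic medium (hindered pyridine as the only base) and the reactivity of a primary triflate should secure.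

**Step 16**
Reactants: 24 (3S,5R)-3-methyl-5-[(1S)-1-[(3S,9R,9aS)-3-[(2S,4S)-4-methyl-5-oxooxolan-2-yl]-2,3,5,6,9,9a-hexahydro-1H-pyrrolo[1,2-a]azepin-9-yl]propyl]oxolan-2-one
Product: 25 (3S,5R)-3-methyl-5-[(1S)-1-[(3S,9R,9aS)-3-[(2S,4S)-4-methyl-5-oxooxolan-2-yl]octahydro-1H-pyrrolo[1,2-a]azepin-9-yl]propyl]oxolan-2-one (target)
Conditions: H2 (1 atm), 10% Pd/C, EtOAc, rt
Reagents that add atoms: none
Why: Hydrogenation of the cis-disubstituted ring alkene creates no stereocentre and should leave both lactones and the tertiary amine intact.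

**Compound list**
1 | (2E)-pent-2-en-1-ol | CC/C=C/CO | starting material
2 | 4,4,5,5-tetramethyl-2-[(2E)-pent-2-en-1-yl]-1,3,2-dioxaborolane | CC/C=C/CB1OC(C)(C)C(C)(C)O1 | intermediate
3 | methyl 4-oxobutanoate | COC(=O)CCC=O | starting material
4 | methyl (4R,5S)-5-ethyl-4-hydroxyhept-6-enoate | CC[C@@H](C=C)[C@H](O)CCC(=O)OC | intermediate
5 | (5R)-5-[(3S)-pent-1-en-3-yl]oxolan-2-one | CC[C@@H](C=C)[C@H]1CCC(=O)O1 | intermediate
6 | (3S,5R)-3-methyl-5-[(3S)-pent-1-en-3-yl]oxolan-2-one | CC[C@@H](C=C)[C@H]1C[C@H](C)C(=O)O1 | intermediate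
7 | (2R)-2-[(2R,4S)-4-methyl-5-oxooxolan-2-yl]butanal | CC[C@@H](C=O)[C@H]1C[C@H](C)C(=O)O1 | intermediate
8 | (3S,4S)-4-[(2R,4S)-4-methyl-5-oxooxolan-2-yl]-1-(trimethylsilyl)hex-1-yn-3-ol | CC[C@@H]([C@H](O)C#C[Si](C)(C)C)[C@H]1C[C@H](C)C(=O)O1 | intermediate
9 | (1Z,3S,4S)-4-[(2R,4S)-4-methyl-5-oxooxolan-2-yl]-1-(trimethylsilyl)hex-1-en-3-ol | CC[C@@H]([C@H](O)/C=C\[Si](C)(C)C)[C@H]1C[C@H](C)C(=O)O1 | intermediate
10 | (3R,4E,6S)-N,N-dimethyl-6-[(2R,4S)-4-methyl-5-oxooxolan-2-yl]-3-(trimethylsilyl)oct-4-enamide | CC[C@@H](/C=C/[C@@H](CC(=O)N(C)C)[Si](C)(C)C)[C@H]1C[C@H](C)C(=O)O1 | intermediate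
11 | (3R,4E,6S)-6-[(2R,4S)-4-methyl-5-oxooxolan-2-yl]-3-(trimethylsilyl)oct-4-enal | CC[C@@H](/C=C/[C@@H](CC=O)[Si](C)(C)C)[C@H]1C[C@H](C)C(=O)O1 | intermediate
12 | (3R,4E,6S)-6-[(2R,4S)-4-methyl-5-oxooxolan-2-yl]-3-(trimethylsilyl)oct-4-en-1-ol | CC[C@@H](/C=C/[C@@H](CCO)[Si](C)(C)C)[C@H]1C[C@H](C)C(=O)O1 | intermediate
13 | (2S)-5-tert-butoxy-2-[(tert-butoxycarbonyl)amino]-5-oxopentanoic acid | CC(C)(C)OC(=O)CC[C@H](NC(=O)OC(C)(C)C)C(=O)O | starting material
14 | tert-butyl (4S)-4-[(tert-butoxycarbonyl)amino]-5-[methoxy(methyl)amino]-5-oxopentanoate | CC(C)(C)OC(=O)CC[C@H](NC(=O)OC(C)(C)C)C(=O)N(C)OC | intermediate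
15 | tert-butyl (4S)-4-[(tert-butoxycarbonyl)amino]-5-oxopentanoate | CC(C)(C)OC(=O)CC[C@H](NC(=O)OC(C)(C)C)C=O | intermediate
16 | 8-tert-butyl 1-ethyl (4S,5S)-5-[(tert-butoxycarbonyl)amino]-4-hydroxy-2-methylideneoctanedioate | CCOC(=O)C(=C)C[C@H](O)[C@H](CCC(=O)OC(C)(C)C)NC(=O)OC(C)(C)C | intermediate
17 | tert-butyl (4S)-4-[(tert-butoxycarbonyl)amino]-4-[(2S)-4-methylidene-5-oxooxolan-2-yl]butanoate | CC(C)(C)OC(=O)CC[C@H](NC(=O)OC(C)(C)C)[C@@H]1CC(=C)C(=O)O1 | intermediate
18 | tert-butyl (4S)-4-[(tert-butoxycarbonyl)amino]-4-[(2S,4S)-4-methyl-5-oxooxolan-2-yl]butanoate | CC(C)(C)OC(=O)CC[C@H](NC(=O)OC(C)(C)C)[C@@H]1C[C@H](C)C(=O)O1 | intermediate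
19 | (4S)-4-amino-4-[(2S,4S)-4-methyl-5-oxooxolan-2-yl]butanoic acid trifluoroacetate | [NH3+][C@@H](CCC(=O)O)[C@@H]1C[C@H](C)C(=O)O1.[O-]C(=O)C(F)(F)F | intermediate
20 | (5S)-5-[(2S,4S)-4-methyl-5-oxooxolan-2-yl]pyrrolidin-2-one | O=C1CC[C@H](N1)[C@@H]1C[C@H](C)C(=O)O1 | intermediate
21 | (2S)-2-[(2S,4S)-4-methyl-5-oxooxolan-2-yl]-3,4-dihydro-2H-pyrrole | C1=N[C@@H](CC1)[C@@H]1C[C@H](C)C(=O)O1 | intermediate
22 | (3R,4E,6S)-6-[(2R,4S)-4-methyl-5-oxooxolan-2-yl]-3-(trimethylsilyl)oct-4-en-1-yl trifluoromethanesulfonate | CC[C@@H](/C=C/[C@@H](CCOS(=O)(=O)C(F)(F)F)[Si](C)(C)C)[C@H]1C[C@H](C)C(=O)O1 | intermediate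
23 | (2S)-2-[(2S,4S)-4-methyl-5-oxooxolan-2-yl]-1-[(3R,4E,6S)-6-[(2R,4S)-4-methyl-5-oxooxolan-2-yl]-3-(trimethylsilyl)oct-4-en-1-yl]-3,4-dihydro-2H-pyrrol-1-ium trifluoromethanesulfonate | C1=[N+](CC[C@@H]([Si](C)(C)C)/C=C/[C@H](CC)[C@H]2C[C@H](C)C(=O)O2)[C@@H](CC1)[C@@H]1C[C@H](C)C(=O)O1.[O-]S(=O)(=O)C(F)(F)F | intermediate
24 | (3S,5R)-3-methyl-5-[(1S)-1-[(3S,9R,9aS)-3-[(2S,4S)-4-methyl-5-oxooxolan-2-yl]-2,3,5,6,9,9a-hexahydro-1H-pyrrolo[1,2-a]azepin-9-yl]propyl]oxolan-2-one | CC[C@@H]([C@H]1/C=C\CCN2[C@H]1CC[C@H]2[C@@H]1C[C@H](C)C(=O)O1)[C@H]1C[C@H](C)C(=O)O1 | intermediate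
25 | (3S,5R)-3-methyl-5-[(1S)-1-[(3S,9R,9aS)-3-[(2S,4S)-4-methyl-5-oxooxolan-2-yl]octahydro-1H-pyrrolo[1,2-a]azepin-9-yl]propyl]oxolan-2-one | CC[C@@H]([C@H]1CCCCN2[C@H]1CC[C@H]2[C@@H]1C[C@H](C)C(=O)O1)[C@H]1C[C@H](C)C(=O)O1 | target

**Step count**
Total: 16 steps. Longest linear sequence: 10 steps (steps 1–8, 15, 16); the other branch (steps 9–14, 15, 16) has 8.

**Steps most likely to fail**

Step 15 (key step). The process at risk is the intermolecular N-alkylation of the imine, which may be slower than elimination or 1,3-elimination of the γ-silyl triflate and self-condensation of the imine. The fallback replaces N-alkylation by N-acylation; it sets out from 12 and returns at 24. Alcohol 12 is oxidized (TEMPO, PhI(OAc)2, MeCN/H2O) to the carboxylic acid F1, which 1-chloro-N,N,2-trimethylprop-1-en-1-amine converts under neutral conditions into the acid chloride F2. Acylation of imine 21 (CH2Cl2, −78 °C → rt) is fast and gives the N-acyliminium chloride F3, which should close by the same allylsilane attack to the bicyclic lactam F4. Hydrosilylation that is selective for the tertiary lactam over the lactones (Zn(OAc)2 cat., (EtO)3SiH, THF, 40 °C) then gives 24.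

Step 14. The process at risk is competing reduction of the lactone by the zirconium hydride, or oligomerization of the aldimine during isolation. The fallback is partial reduction of an N-acyl lactam; it sets out from 20 and returns at 21. Boc2O and DMAP in MeCN give the N-Boc lactam F5, and LiBEt3H in THF at −78 °C reduces the imide-type carbonyl selectively to the N-Boc hemiaminal F6. CF3CO2H in CH2Cl2 followed by aq NaHCO3 removes the carbamate and dehydrates the hemiaminal to 21, which is used at once in step 15.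

Step 5. The process at risk is poor facial selectivity in the substrate-controlled addition to the α-branched aldehyde, which would pass a C9 epimer mixture on to C7 and then to C9 of the target. The fallback is a reagent-controlled reduction; it sets out from 8 as an epimer mixture and returns at 8. MnO2 in CH2Cl2 oxidizes the mixture to the ynone F7. Transfer hydrogenation with RuCl[(S,S)-TsDPEN](p-cymene) in i-PrOH, with the alkynyl group taking the aryl-like position, should then give the (3S)-carbinol 8.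

**Further compounds**
F1 | step 15 | (3R,4E,6S)-6-[(2R,4S)-4-methyl-5-oxooxolan-2-yl]-3-(trimethylsilyl)oct-4-enoic acid | CC[C@@H](/C=C/[C@@H](CC(=O)O)[Si](C)(C)C)[C@H]1C[C@H](C)C(=O)O1
F2 | step 15 | (3R,4E,6S)-6-[(2R,4S)-4-methyl-5-oxooxolan-2-yl]-3-(trimethylsilyl)oct-4-enoyl chloride | CC[C@@H](/C=C/[C@@H](CC(=O)Cl)[Si](C)(C)C)[C@H]1C[C@H](C)C(=O)O1
F3 | step 15 | (2S)-2-[(2S,4S)-4-methyl-5-oxooxolan-2-yl]-1-[(3R,4E,6S)-6-[(2R,4S)-4-methyl-5-oxooxolan-2-yl]-3-(trimethylsilyl)oct-4-enoyl]-3,4-dihydro-2H-pyrrol-1-ium chloride | C1=[N+](C(=O)C[C@@H]([Si](C)(C)C)/C=C/[C@H](CC)[C@H]2C[C@H](C)C(=O)O2)[C@@H](CC1)[C@@H]1C[C@H](C)C(=O)O1.[Cl-]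
F4 | step 15 | (3S,9R,9aS)-3-[(2S,4S)-4-methyl-5-oxooxolan-2-yl]-9-[(1S)-1-[(2R,4S)-4-methyl-5-oxooxolan-2-yl]propyl]-1,2,3,6,9,9a-hexahydro-5H-pyrrolo[1,2-a]azepin-5-one | CC[C@@H]([C@H]1/C=C\CC(=O)N2[C@H]1CC[C@H]2[C@@H]1C[C@H](C)C(=O)O1)[C@H]1C[C@H](C)C(=O)O1
F5 | step 14 | tert-butyl (2S)-2-[(2S,4S)-4-methyl-5-oxooxolan-2-yl]-5-oxopyrrolidine-1-carboxylate | O=C1CC[C@H](N1C(=O)OC(C)(C)C)[C@@H]1C[C@H](C)C(=O)O1
F6 | step 14 | tert-butyl (2S)-5-hydroxy-2-[(2S,4S)-4-methyl-5-oxooxolan-2-yl]pyrrolidine-1-carboxylate | OC1CC[C@H](N1C(=O)OC(C)(C)C)[C@@H]1C[C@H](C)C(=O)O1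
F7 | step 5 | (4R)-4-[(2R,4S)-4-methyl-5-oxooxolan-2-yl]-1-(trimethylsilyl)hex-1-yn-3-one | CC[C@@H](C(=O)C#C[Si](C)(C)C)[C@H]1C[C@H](C)C(=O)O1
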